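**Retrosynthetic overview**

1. Ring labels: A is the phenol ring with its ether O para to OH and the A–B bridge ortho to that O; B is the para-phenylene; C is the ring with OH ortho to its ether O; D is the meta-phenylene. The target comes from its di-O-methyl ether, and this from a macrocyclic stilbene by hydrogenation.
2. The macrocyclic stilbene is opened at the CH=CH of the C–D bridge to an open-chain dialdehyde. An intramolecular McMurry coupling closes the only ring that has to be made, the 18-membered macrocycle, last.
3. Enabling feature: both carbons of the C–D ethano bridge are benzylic (one on ring C para to its OH, one on ring D meta to its ether O), so each can be a formyl carbon. The ortho-linked ring A, the meta-linked rings C and D and the flexible A–B ethano bridge let the two CHO groups meet, and two like termini can be carried as two CO2Me groups without differentiation.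
4. The dialdehyde comes from a diester whose A–B bridge is made by Wittig olefination and hydrogenation, from a D–O–A aldehyde and a B–O–C benzylphosphonium salt.
5. Both diaryl ethers come from SNAr of methyl hydroxybenzoates on fluorobenzaldehydes. All four benzene rings are bought; order: ether bonds, A–B bridge, macrocycle.

Key step: step 9

Remark: the target has no stereocentre. The alkene geometry of 10 and 15 is immaterial because both are hydrogenated, so they are used as E/Z mixtures and written without E/Z descriptors, and the transient carbinol centres of 14 are likewise left undefined.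

**Step 1**
Reactants: 1 methyl 3-hydroxy-4-methoxybenzoate; 2 4-fluorobenzaldehyde
Product: 3 methyl 3-(4-formylphenoxy)-4-methoxybenzoate
Conditions: K2CO3, DMF, 130 °C
Reagents that add atoms: none
Why: SNAr (addition–elimination): the para-formyl group activates the C–F bond of 2 towards the phenoxide of 1, and the methyl ester is inert to anhydrous carbonate.

**Step 2**
Reactants: 3 methyl 3-(4-formylphenoxy)-4-methoxybenzoate
Product: 4 methyl 3-[4-(hydroxymethyl)phenoxy]-4-methoxybenzoate
Conditions: NaBH4, MeOH/THF, 0 °C
Reagents that add atoms: none
Why: Chemoselective borohydride reduction of the aryl aldehyde; a methyl benzoate is not reduced by NaBH4 at 0 °C.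

**Step 3**
Reactants: 4 methyl 3-[4-(hydroxymethyl)phenoxy]-4-methoxybenzoate
Product: 5 {4-[2-methoxy-5-(methoxycarbonyl)phenoxy]benzyl}triphenylphosphonium bromide
Conditions: PPh3·HBr, MeCN, reflux
Reagents that add atoms: triphenylphosphine hydrobromide, [Br-].[PH+](c1ccccc1)(c1ccccc1)c1ccccc1
Why: Direct phosphonium salt formation from a benzylic alcohol: acid-promoted displacement of water at the p-aryloxy-stabilised benzylic carbon by bromide/PPh3, with ester and ethers untouched.

**Step 4**
Reactants: 6 methyl 3-hydroxybenzoate; 7 2-fluoro-5-methoxybenzaldehyde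
Product: 8 methyl 3-(2-formyl-4-methoxyphenoxy)benzoate
Conditions: K2CO3, DMAc, 150 °C
Reagents that add atoms: none
Why: SNAr: the ortho-formyl group stabilises the Meisenheimer adduct at the C–F carbon of 7, and the higher temperature compensates for the retarding para-methoxy group.

**Step 5**
Reactants: 5 {4-[2-methoxy-5-(methoxycarbonyl)phenoxy]benzyl}triphenylphosphonium bromide; 8 methyl 3-(2-formyl-4-methoxyphenoxy)benzoate
Product: 10 methyl 3-[4-(2-{5-methoxy-2-[3-(methoxycarbonyl)phenoxy]phenyl}ethenyl)phenoxy]-4-methoxybenzoate (E/Z mixture), via phosphonium ylide 9 (not isolated)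
Conditions: K2CO3, 18-crown-6 (cat.), CH2Cl2, reflux
Reagents that add atoms: none
Why: Wittig olefination of a semi-stabilised benzylic ylide under solid–liquid phase-transfer conditions that leave methyl esters intact; it builds the A–B bridge carbon skeleton.

**Step 6**
Reactants: 10 methyl 3-[4-(2-{5-methoxy-2-[3-(methoxycarbonyl)phenoxy]phenyl}ethenyl)phenoxy]-4-methoxybenzoate
Product: 11 methyl 3-[4-(2-{5-methoxy-2-[3-(methoxycarbonyl)phenoxy]phenyl}ethyl)phenoxy]-4-methoxybenzoate
Conditions: H2 (1 atm), 10% Pd/C, EtOAc, rt
Reagents that add atoms: none
Why: Heterogeneous catalytic hydrogenation converges both stilbene isomers to the ethano bridge; esters, aryl ethers and diaryl ethers are inert.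

**Step 7**
Reactants: 11 methyl 3-[4-(2-{5-methoxy-2-[3-(methoxycarbonyl)phenoxy]phenyl}ethyl)phenoxy]-4-methoxybenzoate
Product: 12 {3-[4-(2-{2-[3-(hydroxymethyl)phenoxy]-5-methoxyphenyl}ethyl)phenoxy]-4-methoxyphenyl}methanol
Conditions: LiAlH4, THF, 0 °C → rt; Fieser work-up
Reagents that add atoms: none
Why: Two-directional hydride reduction of both aryl methyl esters to the benzylic alcohols; no other reducible group is present.

**Step 8**
Reactants: 12 {3-[4-(2-{2-[3-(hydroxymethyl)phenoxy]-5-methoxyphenyl}ethyl)phenoxy]-4-methoxyphenyl}methanol
Product: 13 3-[4-(2-{2-(3-formylphenoxy)-5-methoxyphenyl}ethyl)phenoxy]-4-methoxybenzaldehyde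
Conditions: Dess–Martin periodinane, CH2Cl2, rt
Reagents that add atoms: none
Why: Dess–Martin oxidation takes both benzylic alcohols to the aldehydes without over-oxidation and without touching the electron-rich rings.

**Step 9**
Reactants: 13 3-[4-(2-{2-(3-formylphenoxy)-5-methoxyphenyl}ethyl)phenoxy]-4-methoxybenzaldehyde
Product: 15 macrocyclic stilbene (the di-O-methyl ether of the target with CH=CH in place of the ring C–ring D CH2–CH2 bridge; E/Z mixture), via titanium pinacolate 14 (not isolated)
Conditions: TiCl4, Zn dust, pyridine, THF, reflux; 13 added by syringe pump (high dilution)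
Reagents that add atoms: none
Why: Low-valent titanium from TiCl4/Zn transfers one electron to each aryl aldehyde of 13, the two ketyl radicals couple on titanium to the pinacolate 14, and at reflux 14 is deoxygenated to the C=C bond, so C–C bond formation, ring closure and removal of both terminal oxygens occur in one operation. The closest known reaction type is the intramolecular McMurry coupling of aromatic dialdehydes to macrocyclic stilbenes and cyclophanes, which is established for diaryl-ether-linked bis(bibenzyl) dialdehydes of this ring size. The 18-membered ring is closed end-to-end by ketyl–ketyl coupling between the formyl carbon on ring C and that on ring D under pseudo-high dilution. No stereocentre remains, since the two carbinol centres of 14 are destroyed on deoxygenation and the alkene geometry of 15 is erased in step 10. The step needs cyclisation to win over intermolecular coupling and needs chemoselectivity for the two CHO groups: the first is secured by slow addition together with the ortho-linked ring A, the meta-linked rings C and D and the flexible A–B ethano bridge, which let the chain fold so that the formyl carbons meet without strain; the second by the absence of any other reducible group, since only aryl methyl ethers and diaryl ethers are present.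

**Step 10**
Reactants: 15 macrocyclic stilbene
Product: 16 di-O-methyl ether of the target (macrocyclic bis(bibenzyl) with OMe on rings A and C)
Conditions: H2 (1 atm), 10% Pd/C, EtOAc/THF, rt
Reagents that add atoms: none
Why: Catalytic hydrogenation saturates the macrocyclic stilbene of either geometry to the C–D ethano bridge; no benzylic C–O bond or other reducible group is present.

**Step 11**
Reactants: 16 di-O-methyl ether of the target
Product: 18 target CNP0135015.0 (free bis-phenol), via bis(dibromoboryl) ether 17 (not isolated)
Conditions: BBr3 (excess), CH2Cl2, −78 °C → rt; then H2O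
Reagents that add atoms: none
Why: Lewis-acid ether cleavage (BBr3 demethylation): bromide attacks the methyl group of the boron-complexed aryl methyl ethers, while the diaryl ether C(sp2)–O bonds cannot be cleaved this way.

**Compound list**

1 | methyl 3-hydroxy-4-methoxybenzoate | COC(=O)c1ccc(OC)c(O)c1 | starting material
2 | 4-fluorobenzaldehyde | O=Cc1ccc(F)cc1 | starting material
3 | methyl 3-(4-formylphenoxy)-4-methoxybenzoate | COC(=O)c1ccc(OC)c(Oc2ccc(C=O)cc2)c1 | intermediate
4 | methyl 3-[4-(hydroxymethyl)phenoxy]-4-methoxybenzoate | COC(=O)c1ccc(OC)c(Oc2ccc(CO)cc2)c1 | intermediate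
5 | {4-[2-methoxy-5-(methoxycarbonyl)phenoxy]benzyl}triphenylphosphonium bromide | COC(=O)c1ccc(OC)c(Oc2ccc(C[P+](c3ccccc3)(c3ccccc3)c3ccccc3)cc2)c1.[Br-] | intermediate
6 | methyl 3-hydroxybenzoate | COC(=O)c1cccc(O)c1 | starting material
7 | 2-fluoro-5-methoxybenzaldehyde | COc1ccc(F)c(C=O)c1 | starting material
8 | methyl 3-(2-formyl-4-methoxyphenoxy)benzoate | COC(=O)c1cccc(Oc2ccc(OC)cc2C=O)c1 | intermediate
9 | {4-[2-methoxy-5-(methoxycarbonyl)phenoxy]benzylidene}triphenylphosphorane (ylide, formed in the flask, not isolated) | COC(=O)c1ccc(OC)c(Oc2ccc(C=P(c3ccccc3)(c3ccccc3)c3ccccc3)cc2)c1 | intermediate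
10 | methyl 3-[4-(2-{5-methoxy-2-[3-(methoxycarbonyl)phenoxy]phenyl}ethenyl)phenoxy]-4-methoxybenzoate (E/Z mixture) | COC(=O)c1cccc(Oc2ccc(OC)cc2C=Cc2ccc(Oc3cc(C(=O)OC)ccc3OC)cc2)c1 | intermediate
11 | methyl 3-[4-(2-{5-methoxy-2-[3-(methoxycarbonyl)phenoxy]phenyl}ethyl)phenoxy]-4-methoxybenzoate | COC(=O)c1cccc(Oc2ccc(OC)cc2CCc2ccc(Oc3cc(C(=O)OC)ccc3OC)cc2)c1 | intermediate
12 | {3-[4-(2-{2-[3-(hydroxymethyl)phenoxy]-5-methoxyphenyl}ethyl)phenoxy]-4-methoxyphenyl}methanol | OCc1cccc(Oc2ccc(OC)cc2CCc2ccc(Oc3cc(CO)ccc3OC)cc2)c1 | intermediate
13 | 3-[4-(2-{2-(3-formylphenoxy)-5-methoxyphenyl}ethyl)phenoxy]-4-methoxybenzaldehyde | O=Cc1cccc(Oc2ccc(OC)cc2CCc2ccc(Oc3cc(C=O)ccc3OC)cc2)c1 | intermediate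
14 | macrocyclic titanium pinacolate (formed in the flask, not isolated; drawn as the Ti(IV) dichloride 1,2-diolate chelate, diastereomer mixture) | COc1ccc2c(c1)CCc1ccc(cc1)Oc1cc(ccc1OC)C1O[Ti](Cl)(Cl)OC1c1cccc(c1)O2 | intermediate
15 | macrocyclic stilbene (di-O-methyl ether of the target with CH=CH as C–D bridge; E/Z mixture) | COc1ccc2c(c1)CCc1ccc(cc1)Oc1cc(ccc1OC)C=Cc1cccc(c1)O2 | intermediate
16 | di-O-methyl ether of the target | COc1ccc2c(c1)CCc1ccc(cc1)Oc1cc(ccc1OC)CCc1cccc(c1)O2 | intermediate
17 | bis(dibromoboryl) ether of the target (formed in the flask, not isolated) | BrB(Br)Oc1ccc2c(c1)CCc1ccc(cc1)Oc1cc(ccc1OB(Br)Br)CCc1cccc(c1)O2 | intermediate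
18 | CNP0135015.0 (macrocyclic bis(bibenzyl) bis-phenol) | Oc1ccc2c(c1)CCc1ccc(cc1)Oc1cc(ccc1O)CCc1cccc(c1)O2 | target

**Total step count:** 11
**Longest linear sequence:** 10 steps (steps 1, 2, 3, 5, 6, 7, 8, 9, 10, 11); step 4 is the convergent branch.

**Steps most likely to fail**

Step 9 (macrocyclisation). Intermolecular ketyl coupling may outrun ring closure and give oligomers, or the reaction may stall at the pinacolate stage. The fallback sets out from 13. Double Wittig methylenation with methylenetriphenylphosphorane (MePPh3Br, KOtBu, THF, 0 °C) should give the bis-styrene F1. Ring-closing olefin metathesis of F1 (second-generation Grubbs catalyst, toluene, 80 °C, high dilution, ethene purged) should then form the same C=C bond. Metathesis is reversible, so oligomers can be channelled back to the ring. The fallback rejoins the route at 15.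

Step 4 (SNAr on the deactivated fluoroarene). Addition of the moderately nucleophilic phenoxide to a C–F carbon that is deactivated by the para-methoxy group may be too slow, and the aldehyde may degrade at the forcing temperature. The fallback sets out from 6 and uses commercial 2-bromo-5-methoxybenzaldehyde (COc1ccc(Br)c(C=O)c1) in a copper-catalysed Ullmann ether synthesis (CuI, N,N-dimethylglycine, Cs2CO3, dioxane, 100 °C). This does not depend on ring activation and is assisted by the ortho-formyl group. It gives 8 directly, so the route is rejoined at 8 with no new intermediate.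

Step 11 (global demethylation). Cleavage of the ring C methyl ether flanked by the aryloxy group may be incomplete, or the Lewis acid may cause electrophilic side reactions on the electron-rich macrocycle. The fallback sets out from 16 and changes the mechanism to nucleophilic SN2 demethylation under basic conditions. Sodium ethanethiolate in DMF at 140 °C should give the disodium bis(phenolate) F2, which on acidification with aqueous HCl gives 18, the end of the route.

**Further compounds**

F1 | step 9 | 1-ethenyl-3-[4-(2-{2-(3-ethenylphenoxy)-5-methoxyphenyl}ethyl)phenoxy]-4-methoxybenzene (bis-styrene) | C=Cc1cccc(Oc2ccc(OC)cc2CCc2ccc(Oc3cc(C=C)ccc3OC)cc2)c1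
F0 | step 4 | none | none
F2 | step 11 | disodium bis(phenolate) of 18 | [Na+].[Na+].[O-]c1ccc2c(c1)CCc1ccc(cc1)Oc1cc(ccc1[O-])CCc1cccc(c1)O2
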